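**Retrosynthetic overview**

- The strategy rests on the only ring, the 3-alkyl-5,6-dihydro-2H-pyran-2-one, whose C6 (O-bearing, allylic, the sole stereocentre) lies at the seam of two ten-carbon pieces.
- Ring bonds C5–C6 and O1–C2 are cut together, giving a 2-(acetoxymethyl) enal and a homoprenyl-bearing four-carbon ester dienolate, to be reunited in one catalytic asymmetric vinylogous aldol–lactonisation.
- The enal goes back through allylic oxidation, lipase differentiation of a geminal bis(acetoxymethyl) alkene, ester reduction and Knoevenagel condensation to a C7 aldehyde excised from nerol, which supplies the Z allylic alcohol end.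
- The dienolate goes back to ethyl crotonate and 5-bromo-2-methylpent-2-ene by deconjugative α-alkylation.
- Ring order: both halves stay open-chain; the single ring forms in the coupling step and only a desilylation follows.

Key step: step 12

Assumption: one antipode of Tol-BINAP is taken to steer the dienolate to the aldehyde face that gives 6R, by analogy with aryl and alkenyl aldehydes in this catalyst system; which one to use is settled by a first run.

**Route**

Step 1
Reactants: 1 nerol, (2Z)-3,7-dimethylocta-2,6-dien-1-ol
Product: 2 neryl tert-butyldiphenylsilyl ether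
Conditions: t-BuPh2SiCl, imidazole, DMF, 0 °C to rt
Reagents that add atoms: tert-butyldiphenylsilyl chloride, CC(C)(C)[Si](Cl)(c1ccccc1)c1ccccc1
Why: Imidazole-promoted silylation of a primary alcohol should be clean, and the bulky silyl ether is chosen because it should withstand the later bromohydrin, periodic acid, TiCl4, hydride and catalytic fluoride conditions.

Step 2
Reactants: 2 neryl tert-butyldiphenylsilyl ether
Product: 3 (6Z)-3-bromo-8-(tert-butyldiphenylsilyloxy)-2,6-dimethyloct-6-en-2-ol (racemic)
Conditions: NBS, THF/H2O, 0 °C
Reagents that add atoms: N-bromosuccinimide, O=C1CCC(=O)N1Br; water, O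
Why: Bromohydrin formation should pick the electron-rich terminal trisubstituted alkene over the 2,3-alkene, which is deactivated and shielded by the allylic silyloxy group, with water opening the bromonium ion at the tertiary carbon.

Step 3
Reactants: 3 (6Z)-3-bromo-8-(tert-butyldiphenylsilyloxy)-2,6-dimethyloct-6-en-2-ol
Product: 4 tert-butyl{[(2Z)-5-(3,3-dimethyloxiran-2-yl)-3-methylpent-2-en-1-yl]oxy}diphenylsilane (racemic terminal epoxide)
Conditions: K2CO3, MeOH, rt
Reagents that add atoms: none
Why: Intramolecular Williamson etherification, the tertiary alkoxide displacing the adjacent secondary bromide, should close the epoxide without touching the silyl ether or the Z alkene.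

Step 4
Reactants: 4 terminal epoxide
Product: 6 (4Z)-6-(tert-butyldiphenylsilyloxy)-4-methylhex-4-enal, via glycol 5 (not isolated)
Conditions: HIO4·2H2O, THF/Et2O, 0 °C
Reagents that add atoms: water, O (taken up in glycol 5; the aldehyde oxygen of 6 is the former epoxide oxygen)
Why: Periodic acid should hydrate the trisubstituted epoxide to glycol 5 and cleave it at once (Malaprade glycol cleavage) to the aldehyde and acetone, leaving the Z allylic silyl ether intact.

Step 5
Reactants: 6 (4Z)-6-(tert-butyldiphenylsilyloxy)-4-methylhex-4-enal; 7 dimethyl malonate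
Product: 8 dimethyl 2-[(4Z)-6-(tert-butyldiphenylsilyloxy)-4-methylhex-4-en-1-ylidene]malonate
Conditions: TiCl4, pyridine, THF, 0 °C to rt
Reagents that add atoms: none
Why: The TiCl4/pyridine variant of the Knoevenagel condensation is the dependable one for enolisable aliphatic aldehydes, and the THF/pyridine-buffered Lewis acid should spare the allylic silyl ether.

Step 6
Reactants: 8 alkylidene malonate
Product: 9 2-[(4Z)-6-(tert-butyldiphenylsilyloxy)-4-methylhex-4-en-1-ylidene]propane-1,3-diol
Conditions: i-Bu2AlH (5 equiv), CH2Cl2, −78 to −20 °C; aq. KNaC4H4O6 work-up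
Reagents that add atoms: none
Why: Excess i-Bu2AlH at low temperature should reduce both esters by 1,2-addition to the allylic diol faster than it delivers hydride in conjugate fashion, and the new alkene carries two identical arms so no geometry question arises yet.

Step 7
Reactants: 9 2-alkylidenepropane-1,3-diol
Product: 10 2-[(4Z)-6-(tert-butyldiphenylsilyloxy)-4-methylhex-4-en-1-ylidene]propane-1,3-diyl diacetate
Conditions: Ac2O, pyridine, DMAP (cat.), CH2Cl2, 0 °C to rt
Reagents that add atoms: acetic anhydride, CC(=O)OC(C)=O
Why: DMAP-catalysed acylation of two unhindered primary allylic alcohols should go to completion.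

Step 8
Reactants: 10 diacetate
Product: 11 (2Z,6Z)-8-(tert-butyldiphenylsilyloxy)-2-(hydroxymethyl)-6-methylocta-2,6-dien-1-yl acetate (acetoxymethyl arm cis to the chain, hydroxymethyl arm cis to the vinylic hydrogen)
Conditions: Burkholderia cepacia lipase, pH 7 buffer (KH2PO4/K2HPO4), acetone cosolvent, rt, halted after one equivalent of acetate is released
Reagents that add atoms: none
Why: Lipase-catalysed regioselective hydrolysis of 2-alkylidenepropane-1,3-diyl diacetates should remove the acetate on the less hindered arm, the one cis to the vinylic hydrogen, which fixes the geometry of the trisubstituted alkene, while the neutral pH suppresses acetyl migration.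

Step 9
Reactants: 11 Z-monoacetate
Product: 12 (2E,6Z)-8-(tert-butyldiphenylsilyloxy)-2-formyl-6-methylocta-2,6-dien-1-yl acetate (formyl group trans to the chain)
Conditions: MnO2 (activated, excess), CH2Cl2, rt
Reagents that add atoms: none
Why: Neutral MnO2 oxidation of a primary allylic alcohol should give the enal without acetyl migration or over-oxidation, and the E enal obtained is also the thermodynamically preferred geometry.

Step 10
Reactants: 13 ethyl crotonate, ethyl (E)-but-2-enoate; 14 5-bromo-2-methylpent-2-ene
Product: 16 ethyl 2-ethenyl-6-methylhept-5-enoate (racemic), via lithium dienolate 15 (not isolated)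
Conditions: LiN(i-Pr)2, THF/DMPU, −78 °C; then 14, −78 °C to rt
Reagents that add atoms: none
Why: γ-Deprotonation of the crotonate in the presence of DMPU gives the extended lithium dienolate, which alkylates at its α-carbon (deconjugative α-alkylation) to give the β,γ-unsaturated ester, DMPU also suppressing amide conjugate addition and speeding the SN2 step.

Step 11
Reactants: 16 ethyl 2-ethenyl-6-methylhept-5-enoate
Product: 18 {[1-ethoxy-2-(4-methylpent-3-en-1-yl)buta-1,3-dien-1-yl]oxy}trimethylsilane (mixture of ketene acetal geometries), via lithium dienolate 17 (not isolated)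
Conditions: LiN(i-Pr)2, THF, −78 °C; Me3SiCl, −78 to 0 °C; pentane, filtration, concentration
Reagents that add atoms: chlorotrimethylsilane, C[Si](C)(C)Cl
Why: The α-hydrogen, activated by both the ester and the vinyl group, is removed cleanly and the ester dienolate is O-silylated to the silyl ketene acetal; the stereocentre of 16 is erased and both acetal geometries should funnel into the same metal dienolate.

Step 12
Reactants: 12 (2E,6Z)-2-(acetoxymethyl) enal; 18 silyl dienolate (1.5 equiv)
Product: 21 (6R)-6-[(2E,6Z)-1-acetoxy-8-(tert-butyldiphenylsilyloxy)-6-methylocta-2,6-dien-2-yl]-3-(4-methylpent-3-en-1-yl)-5,6-dihydro-2H-pyran-2-one, via copper dienolate 19 (not isolated), via open-chain copper aldolate 20 (not isolated)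
Conditions: Cu(OTf)2 (10 mol %), Tol-BINAP (11 mol %; ligand antipode chosen for (6R)-21), Bu4N[Ph3SiF2] (20 mol %), THF, 0 °C to rt; pH 7 buffer work-up
Reagents that add atoms: none
Why: Fluoride on the Tol-BINAP copper centre (the divalent copper salt being reduced in the flask by a little of 18) takes silicon from 18 to give the monovalent copper dienolate 19, whose unsubstituted γ-carbon adds to the aldehyde carbon of 12 through a closed, s-cis, hetero-Diels–Alder-like transition state to give the Z-configured aldolate 20 (bond C5–C6), after which the alkoxide attacks the ethyl ester carbon and expels ethoxide (bond O1–C2), which strips silicon from the next molecule of 18 and restarts the cycle. The closest known reaction type is the Tol-BINAP copper fluoride catalysed vinylogous Mukaiyama aldol of ester-derived silyl dienolates with aldehydes, which delivers 5,6-dihydropyran-2-ones directly. The one ring is closed by 6-exo-trig acyl substitution of the aldolate oxygen on the ester, so the sequence amounts to a formal [4+2] annulation that also joins the two C10 halves. The new stereocentre C6 is set under catalyst control, the chiral bisphosphine on copper exposing one face of the bound aldehyde, with the ligand used as the enantiomer that delivers the R product. The step needs γ- over α-attack, secured by the fully substituted α-carbon carrying the homoprenyl chain, and 1,2- over conjugate or SN2′ attack, secured by the substituted β-carbon of the enal and its lack of an α-hydrogen. The near-neutral, base-free medium should leave the allylic acetate, the silyl ether and the three trisubstituted alkenes untouched.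

Step 13
Reactants: 21 silyl-protected lactone
Product: 22 (6R)-6-[(2E,6Z)-1-acetoxy-8-hydroxy-6-methylocta-2,6-dien-2-yl]-3-(4-methylpent-3-en-1-yl)-5,6-dihydro-2H-pyran-2-one (target)
Conditions: HF·pyridine, pyridine, THF, 0 °C to rt
Reagents that add atoms: none
Why: Pyridine-buffered HF should cleave the primary Si–O bond (fluoride-mediated desilylation) under mildly acidic conditions, where the acetate cannot migrate or hydrolyse and the lactone and its C6 stereocentre are not disturbed.

**Compound list**

1 | nerol, (2Z)-3,7-dimethylocta-2,6-dien-1-ol | CC(C)=CCC/C(C)=C\CO | starting material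
2 | neryl tert-butyldiphenylsilyl ether | CC(C)=CCC/C(C)=C\CO[Si](c1ccccc1)(c1ccccc1)C(C)(C)C | intermediate
3 | (6Z)-3-bromo-8-(tert-butyldiphenylsilyloxy)-2,6-dimethyloct-6-en-2-ol, racemic | CC(C)(O)C(Br)CC/C(C)=C\CO[Si](c1ccccc1)(c1ccccc1)C(C)(C)C | intermediate
4 | tert-butyl{[(2Z)-5-(3,3-dimethyloxiran-2-yl)-3-methylpent-2-en-1-yl]oxy}diphenylsilane, racemic | CC1(C)OC1CC/C(C)=C\CO[Si](c1ccccc1)(c1ccccc1)C(C)(C)C | intermediate
5 | (6Z)-8-(tert-butyldiphenylsilyloxy)-2,6-dimethyloct-6-ene-2,3-diol, racemic glycol, not isolated | CC(C)(O)C(O)CC/C(C)=C\CO[Si](c1ccccc1)(c1ccccc1)C(C)(C)C | intermediate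
6 | (4Z)-6-(tert-butyldiphenylsilyloxy)-4-methylhex-4-enal | O=CCC/C(C)=C\CO[Si](c1ccccc1)(c1ccccc1)C(C)(C)C | intermediate
7 | dimethyl malonate | COC(=O)CC(=O)OC | starting material
8 | dimethyl 2-[(4Z)-6-(tert-butyldiphenylsilyloxy)-4-methylhex-4-en-1-ylidene]malonate | COC(=O)C(=CCC/C(C)=C\CO[Si](c1ccccc1)(c1ccccc1)C(C)(C)C)C(=O)OC | intermediate
9 | 2-[(4Z)-6-(tert-butyldiphenylsilyloxy)-4-methylhex-4-en-1-ylidene]propane-1,3-diol | OCC(=CCC/C(C)=C\CO[Si](c1ccccc1)(c1ccccc1)C(C)(C)C)CO | intermediate
10 | 2-[(4Z)-6-(tert-butyldiphenylsilyloxy)-4-methylhex-4-en-1-ylidene]propane-1,3-diyl diacetate | CC(=O)OCC(=CCC/C(C)=C\CO[Si](c1ccccc1)(c1ccccc1)C(C)(C)C)COC(C)=O | intermediate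
11 | (2Z,6Z)-8-(tert-butyldiphenylsilyloxy)-2-(hydroxymethyl)-6-methylocta-2,6-dien-1-yl acetate | CC(=O)OC/C(=C\CC/C(C)=C\CO[Si](c1ccccc1)(c1ccccc1)C(C)(C)C)CO | intermediate
12 | (2E,6Z)-8-(tert-butyldiphenylsilyloxy)-2-formyl-6-methylocta-2,6-dien-1-yl acetate | CC(=O)OC/C(=C\CC/C(C)=C\CO[Si](c1ccccc1)(c1ccccc1)C(C)(C)C)C=O | intermediate
13 | ethyl crotonate, ethyl (E)-but-2-enoate | C/C=C/C(=O)OCC | starting material
14 | 5-bromo-2-methylpent-2-ene | CC(C)=CCCBr | starting material
15 | lithium dienolate of ethyl crotonate, not isolated | C=CC=C(OCC)O[Li] | intermediate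
16 | ethyl 2-ethenyl-6-methylhept-5-enoate, racemic | C=CC(CCC=C(C)C)C(=O)OCC | intermediate
17 | lithium dienolate of 16, not isolated | C=CC(CCC=C(C)C)=C(OCC)O[Li] | intermediate
18 | {[1-ethoxy-2-(4-methylpent-3-en-1-yl)buta-1,3-dien-1-yl]oxy}trimethylsilane, mixture of ketene acetal geometries | C=CC(CCC=C(C)C)=C(OCC)O[Si](C)(C)C | intermediate
19 | monovalent copper dienolate of 16, bisphosphine omitted, not isolated | C=CC(CCC=C(C)C)=C(OCC)O[Cu] | intermediate
20 | open-chain monovalent copper aldolate, ethyl (2Z,5R) δ-oxido enoate, bisphosphine omitted, not isolated | CCOC(=O)/C(CCC=C(C)C)=C\C[C@@H](O[Cu])/C(COC(C)=O)=C/CC/C(C)=C\CO[Si](c1ccccc1)(c1ccccc1)C(C)(C)C | intermediate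
21 | (6R)-6-[(2E,6Z)-1-acetoxy-8-(tert-butyldiphenylsilyloxy)-6-methylocta-2,6-dien-2-yl]-3-(4-methylpent-3-en-1-yl)-5,6-dihydro-2H-pyran-2-one | CC(=O)OC/C(=C\CC/C(C)=C\CO[Si](c1ccccc1)(c1ccccc1)C(C)(C)C)[C@H]1CC=C(CCC=C(C)C)C(=O)O1 | intermediate
22 | (6R)-6-[(2E,6Z)-1-acetoxy-8-hydroxy-6-methylocta-2,6-dien-2-yl]-3-(4-methylpent-3-en-1-yl)-5,6-dihydro-2H-pyran-2-one | CC(=O)OC/C(=C\CC/C(C)=C\CO)[C@H]1CC=C(CCC=C(C)C)C(=O)O1 | target

**Step count**

Total steps: 13. Longest linear sequence: 11 (steps 1 to 9, then 12 and 13). The dienolate branch (steps 10 and 11) joins at step 12.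

**Steps most likely to fail**

1. Step 12.
- What may go wrong: facial selectivity at this α-branched enal may be poor; the open-chain adduct may form with E geometry and so be unable to lactonise; the copper aldolate may pick up the neighbouring acetyl group instead of closing on the ester; or a nucleophile may displace the allylic acetate in SN2′ fashion.
- Fallback: it sets out from enal 12 and bromide 14 and rejoins the route at lactone 21, building the ring by allylation, esterification and ring-closing metathesis instead.
  - Enal 12 would be allylated at −78 °C with the antipode of B-allyldiisopinocampheylborane that gives the R carbinol (by analogy with aryl aldehydes, the reagent derived from (−)-α-pinene), with ethanolamine work-up to spare the acetate, giving homoallylic alcohol F1.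
  - Separately, bromide 14 would alkylate triethyl phosphonoacetate (NaH, DMF) to give phosphonate F2.
  - Horner–Wadsworth–Emmons reaction of F2 with aqueous formaldehyde and K2CO3 should give ethyl 6-methyl-2-methylidenehept-5-enoate F3, and LiOH saponification the acid F4.
  - Steglich esterification of F1 with F4 (DCC, DMAP) would give diene ester F5.
  - Ring-closing metathesis of F5 with second-generation Grubbs catalyst in warm toluene should join the terminal vinyl group to the 1,1-disubstituted acrylate, closing the C3=C4 bond of the ring and giving 21.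

2. Step 6.
- What may go wrong: hydride may be delivered in conjugate fashion to the strongly electrophilic alkylidene malonate, leading to saturated or over-reduced material instead of the allylic diol.
- Fallback: it sets out from aldehyde 6 and rejoins the route at diol 9, bypassing the malonate.
  - Morita–Baylis–Hillman reaction of 6 with methyl acrylate (DABCO) would give the β-hydroxy α-methylene ester F6.
  - Acetylation would give the secondary acetate F7.
  - DABCO-mediated allylic transposition would move the acetate to the primary position, giving methyl (2E,6Z)-2-(acetoxymethyl) enoate F8.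
  - i-Bu2AlH would then reduce the single conjugated ester by 1,2-addition and cleave the acetate, giving 9.

3. Step 8.
- What may go wrong: the enzyme may discriminate poorly between the two acetoxymethyl arms, or the acetyl group may migrate in the monoacetate, eroding the alkene geometry.
- Fallback: it sets out from diol 9 and rejoins the route at enal 12, relying on thermodynamic control of the enal geometry instead of the enzyme.
  - Non-enzymatic monoacetylation of 9 (one equivalent of acetyl chloride, 2,4,6-collidine, −78 °C, with recycling of diol and diacetate) would give 11 together with its regioisomer, the (2E,6Z)-monoacetate F9.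
  - MnO2 oxidation of the mixture would give 12 and its geometric isomer, the (2Z,6Z)-enal F10. These two share one constitution and differ only in enal geometry.
  - Equilibration with catalytic iodine in CH2Cl2 under ambient light should convert F10 into the thermodynamically preferred E enal 12.

**Further compounds**

F1 | step 12 | (2E,6Z)-2-[(1R)-1-hydroxybut-3-en-1-yl]-8-(tert-butyldiphenylsilyloxy)-6-methylocta-2,6-dien-1-yl acetate | C=CC[C@@H](O)/C(COC(C)=O)=C/CC/C(C)=C\CO[Si](c1ccccc1)(c1ccccc1)C(C)(C)C
F2 | step 12 | ethyl 2-(diethoxyphosphoryl)-6-methylhept-5-enoate | CCOC(=O)C(CCC=C(C)C)P(=O)(OCC)OCC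
F3 | step 12 | ethyl 6-methyl-2-methylidenehept-5-enoate | C=C(CCC=C(C)C)C(=O)OCC
F4 | step 12 | 6-methyl-2-methylidenehept-5-enoic acid | C=C(CCC=C(C)C)C(=O)O
F5 | step 12 | (1R)-1-[(2E,6Z)-1-acetoxy-8-(tert-butyldiphenylsilyloxy)-6-methylocta-2,6-dien-2-yl]but-3-en-1-yl 6-methyl-2-methylidenehept-5-enoate | C=CC[C@@H](OC(=O)C(=C)CCC=C(C)C)/C(COC(C)=O)=C/CC/C(C)=C\CO[Si](c1ccccc1)(c1ccccc1)C(C)(C)C
F6 | step 6 | methyl (6Z)-8-(tert-butyldiphenylsilyloxy)-3-hydroxy-6-methyl-2-methylideneoct-6-enoate, racemic | C=C(C(=O)OC)C(O)CC/C(C)=C\CO[Si](c1ccccc1)(c1ccccc1)C(C)(C)C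
F7 | step 6 | methyl (6Z)-3-acetoxy-8-(tert-butyldiphenylsilyloxy)-6-methyl-2-methylideneoct-6-enoate, racemic | C=C(C(=O)OC)C(OC(C)=O)CC/C(C)=C\CO[Si](c1ccccc1)(c1ccccc1)C(C)(C)C
F8 | step 6 | methyl (2E,6Z)-2-(acetoxymethyl)-8-(tert-butyldiphenylsilyloxy)-6-methylocta-2,6-dienoate | COC(=O)/C(COC(C)=O)=C/CC/C(C)=C\CO[Si](c1ccccc1)(c1ccccc1)C(C)(C)C
F9 | step 8 | (2E,6Z)-8-(tert-butyldiphenylsilyloxy)-2-(hydroxymethyl)-6-methylocta-2,6-dien-1-yl acetate | CC(=O)OC/C(=C/CC/C(C)=C\CO[Si](c1ccccc1)(c1ccccc1)C(C)(C)C)CO
F10 | step 8 | (2Z,6Z)-8-(tert-butyldiphenylsilyloxy)-2-formyl-6-methylocta-2,6-dien-1-yl acetate | CC(=O)OC/C(=C/CC/C(C)=C\CO[Si](c1ccccc1)(c1ccccc1)C(C)(C)C)C=O
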